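Ring A is disconnected at C2–C3. (R)-Carvone supplies ring B: its stereocentre becomes C5, its enone C7–C8(Me)–C9, its isopropenyl group C4, C18 and the acyl carbon C3. A C3→O6 γ-lactone, from iodolactonisation, sets the 6β oxygen and steers hydroxymethylation (C19) to the β face of C4, then is opened to a Weinreb amide. The key step turns the two-carbon arm on quaternary C10 into a C2 alkyllithium that acylates itself on C3 and closes ring A as the 3-ketone; it exploits the non-enolisable C3 acyl group flanked by quaternary C4 and the 1,6 relation of C2 and C3 across the C5–C10 bond. Directed reduction, acylation and B-alkyl Suzuki coupling finish.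

Key step: step 11

Remark: atoms are numbered as in the labdane skeleton of the target (ring A: C1–C5 and C10; ring B: C5–C10; C17 on C8; C18 the 4α-methyl; C19 the 4β-CH2O; C20 on C10; side chain C11–C16; β is the face of C20), and 2-chloroethyl trifluoromethanesulfonate and tert-butyl but-2-ynoate are taken as purchasable.

Step 1
Reactants: 1 (R)-(−)-carvone
Product: 3 (5R,6S)-6-methylcarvone, via lithium enolate 2 (not isolated)
Conditions: LiN(i-Pr)2, THF, −78 °C; MeI, −78 → 0 °C
Reagents that add atoms: iodomethane, CI
Why: Kinetic α′-deprotonation gives the cross-conjugated enolate, which is C-methylated (enolate alkylation) mainly anti to the isopropenyl group; the configuration at this carbon (future C10) is erased again in step 2.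

Step 2
Reactants: 3 (5R,6S)-6-methylcarvone
Product: 5 (5S,6S)-6-(2-chloroethyl)-6-methylcarvone, via lithium enolate 4 (not isolated)
Conditions: LiN(i-Pr)2, THF, −78 → 0 °C; ClCH2CH2OTf, −78 → −20 °C
Reagents that add atoms: 2-chloroethyl trifluoromethanesulfonate, ClCCOS(=O)(=O)C(F)(F)F
Why: Enolate alkylation with a primary triflate builds quaternary C10; the electrophile should enter anti to the neighbouring isopropenyl group, so the C1–C2 arm becomes trans to C4 and C20 cis to it, the relative configuration of the trans-fused decalin.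

Step 3
Reactants: 5 (5S,6S)-6-(2-chloroethyl)-6-methylcarvone
Product: 7 primary alcohol (isopropenyl converted to 1-hydroxypropan-2-yl), via alkylborane 6 (not isolated)
Conditions: 9-BBN, THF, 0 °C → rt; NaBO3·4H2O, H2O, rt
Reagents that add atoms: sodium perborate, [Na+].[O-]OB=O
Why: Hydroboration–oxidation; 9-BBN should add to the 1,1-disubstituted alkene (boron on the terminal carbon, future C3) and leave the electron-poor, hindered enone, and perborate oxidises the borane without epoxidising the enone; the new centre at C4 forms as both epimers and is erased in step 8.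

Step 4
Reactants: 7 primary alcohol
Product: 8 enone carboxylic acid (C3 as CO2H)
Conditions: TEMPO (cat.), PhI(OAc)2, MeCN/H2O 1:1, rt
Reagents that add atoms: water, O
Why: TEMPO/PhI(OAc)2 oxidation of the primary alcohol runs through the aldehyde hydrate to the carboxylic acid and does not touch the enone or the chloride.

Step 5
Reactants: 8 enone carboxylic acid
Product: 10 deconjugated (C6=C7) keto acid, via dilithium dienolate 9 (not isolated)
Conditions: LiN(i-Pr)2 (2.4 equiv), THF, −78 → −40 °C; inverse quench into AcOH, −78 °C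
Reagents that add atoms: none
Why: Deconjugation of the enone: with C10 quaternary the only acidic C–H of the ketone is at C6 (γ), the carboxylate α-position being spared at low temperature, and kinetic protonation of the extended dienolate at C8 gives the C6=C7 isomer needed for lactonisation.

Step 6
Reactants: 10 deconjugated keto acid
Product: 12 enone γ-lactone (C3 carbonyl to 6β-O), via iodolactone 11 (not isolated)
Conditions: I2, NaHCO3, MeCN/H2O, 0 °C, dark; then DBU, rt
Reagents that add atoms: none
Why: Iodolactonisation (5-exo, anti addition) delivers the carboxylate oxygen to C6 on the face that carries C4, which sets the 6β C–O bond in a cis-fused γ-lactone, and the resulting β-iodo ketone loses HI by E1cB elimination to restore the C7=C8 enone.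

Step 7
Reactants: 12 enone γ-lactone
Product: 14 enol triflate lactone, via lithium enolate 13 (not isolated)
Conditions: LiBH(s-Bu)3, THF, −78 °C; N-(5-chloropyridin-2-yl)triflimide, −78 → 0 °C
Reagents that add atoms: N-(5-chloropyridin-2-yl)-1,1,1-trifluoro-N-(trifluoromethylsulfonyl)methanesulfonamide, FC(F)(F)S(=O)(=O)N(c1ccc(Cl)cn1)S(=O)(=O)C(F)(F)F
Why: Conjugate (1,4) reduction gives the regiodefined C8=C9 enolate, which is O-sulfonylated by the Comins reagent to the tetrasubstituted enol triflate; this fixes the 8,9-alkene and removes the enolisable ketone before the strongly basic steps.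

Step 8
Reactants: 14 enol triflate lactone
Product: 16 hydroxymethyl lactone (C4 quaternary), via lactone enolate 15 (not isolated)
Conditions: LiN(i-Pr)2, THF, −78 °C; CH2O (gas, from cracked paraformaldehyde), −78 °C; aq. NH4Cl
Reagents that add atoms: formaldehyde, C=O
Why: Aldol addition of the lactone enolate to formaldehyde on the convex face of the cis-fused bicycle (anti to C10) makes quaternary C4 with the hydroxymethyl group (C19) on the face of H5 and the methyl group (C18) on the face of C10, which becomes 4β-CH2OH and 4α-CH3 once ring A is closed through C3.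

Step 9
Reactants: 16 hydroxymethyl lactone
Product: 17 iodoethyl hydroxymethyl lactone
Conditions: NaI, butan-2-one, 80 °C
Reagents that add atoms: sodium iodide, [Na+].[I-]
Why: Finkelstein halide exchange (SN2) at the unhindered primary carbon C2, driven by precipitation of NaCl, gives the iodide needed for lithium exchange.

Step 10
Reactants: 17 iodoethyl hydroxymethyl lactone
Product: 19 bis(trimethylsilyl) ether of the ring-opened Weinreb amide, via hydroxy amide 18 (not isolated)
Conditions: MeNH(OMe)·HCl, i-PrMgCl, THF, −15 → 0 °C; then Me3SiCl, 0 °C → rt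
Reagents that add atoms: N,O-dimethylhydroxylamine hydrochloride, CNOC.Cl; chlorotrimethylsilane, C[Si](C)(C)Cl
Why: Weinreb amide formation by aminolysis of the lactone with the chloromagnesium amide, followed by O-silylation of both magnesium alkoxides to block relactonisation; the lactone has to be opened because it holds C3 between C6 and C10, out of reach of the C10 arm, whereas the amide can rotate about C4–C5.

Step 11
Reactants: 19 bis(trimethylsilyl) ether of the Weinreb amide
Product: 22 6β,19-dihydroxy-3-oxo-11,12,13,14,15,16-hexanorlabd-8-en-9-yl triflate, via alkyllithium 20 (not isolated), via tetrahedral adduct 21 (not isolated)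
Conditions: t-BuLi (2.1 equiv), Et2O/pentane, −78 → −20 °C; then 1 M HCl, THF, 0 °C
Reagents that add atoms: none
Why: Iodine–lithium exchange with t-BuLi (the second equivalent destroys t-BuI) should be faster at −78 °C than attack on the amide or on the triflate sulfur and gives the primary C2 alkyllithium, which adds to the C3 Weinreb amide to give a five-membered Li–O–N chelate that survives until acidic work-up, so that only one C–C bond is formed and the 3-ketone is released together with both hydroxyl groups. The closest known reaction type is the Parham/Cooke anionic cyclisation, here as an intramolecular Weinreb ketone synthesis. Ring A closes in the 6-exo-trig mode through a chair in which the C19 arm is axial and C18 equatorial, a geometry that is open only after step 10 has freed the C4–C5 bond. No stereocentre is created in the product (C3 is trigonal); C4, C5 and C10 are carried through unchanged and fix the trans ring fusion. The step needs chemoselectivity for exchange over deprotonation and for mono-addition, which the substrate secures by having no acidic C–H or O–H (C4 is quaternary, both hydroxyls are silylated, the ring B ketone is masked as the enol triflate) and by the chelated adduct.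

Step 12
Reactants: 22 keto diol
Product: 23 3α,6β,19-trihydroxy-11,12,13,14,15,16-hexanorlabd-8-en-9-yl triflate
Conditions: Me4NBH(OAc)3, MeCN/AcOH 1:1, −20 → 0 °C
Reagents that add atoms: none
Why: Hydroxyl-directed reduction (Evans–Saksena): the β-axial 19-OH binds the acetoxyborohydride and delivers hydride to the β face of the C3 ketone, so the new alcohol should be 3α (axial, anti to C19).

Step 13
Reactants: 23 triol
Product: 24 6β-hydroxy-3α,19-bis(3-methylbutanoyloxy)-11,12,13,14,15,16-hexanorlabd-8-en-9-yl triflate
Conditions: (Me2CHCH2CO)2O (2.5 equiv), DMAP (cat.), pyridine, CH2Cl2, 0 °C → rt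
Reagents that add atoms: 3-methylbutanoic anhydride, CC(C)CC(=O)OC(=O)CC(C)C
Why: DMAP-catalysed acylation of the primary 19-OH and the 3α-OH; the 6β-OH, which is 1,3-diaxial to both C20 and the C19 arm, should stay free under these conditions.

Step 14
Reactants: 25 tert-butyl but-2-ynoate
Product: 27 tert-butyl (2E)-3-methylpenta-2,4-dienoate, via alkenylcopper 26 (not isolated)
Conditions: CH2=CHMgBr, CuBr·SMe2, THF, −78 °C; then MeOH and aq. NH4Cl at −78 °C
Reagents that add atoms: vinylmagnesium bromide, C=C[Mg]Br
Why: syn-Carbocupration (conjugate addition) of vinylcopper to the ynoate at low temperature and protonation of the alkenylcopper with retention should give the (2E)-dienoate.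

Step 15
Reactants: 24 diester enol triflate; 27 tert-butyl (2E)-3-methylpenta-2,4-dienoate
Product: 29 tert-butyl 6β-hydroxy-3α,19-bis(3-methylbutanoyloxy)labda-8,13E-dien-15-oate, via alkylborane 28 (not isolated)
Conditions: 27, 9-BBN, THF, 0 °C → rt; then 24, Pd(dppf)Cl2 (10 mol%), AsPh3, Cs2CO3, DMF/THF/H2O, 50 °C
Reagents that add atoms: none
Why: B-alkyl Suzuki–Miyaura coupling: 9-BBN adds anti-Markovnikov to the terminal alkene of 27 only, and the alkylborane couples with the enol triflate to form the C9–C11 bond, the (13E)-alkene being carried in unchanged.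

Step 16
Reactants: 29 tert-butyl ester
Product: 30 6β-hydroxy-3α,19-bis(3-methylbutanoyloxy)labda-8,13E-dien-15-oic acid (CNP0333611.1)
Conditions: CF3CO2H/CH2Cl2 1:4, 0 °C
Reagents that add atoms: none
Why: Acidolysis of the tert-butyl ester (loss of 2-methylpropene) frees the C15 acid without touching the two isovalerates; the tetrasubstituted 8,9-alkene is the thermodynamically favoured position and should not move.

Compound list

1 | (R)-(−)-carvone, (5R)-2-methyl-5-(prop-1-en-2-yl)cyclohex-2-en-1-one | CC1=CC[C@@H](C(C)=C)CC1=O | starting material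
2 | kinetic lithium enolate of 1 (C9–OLi, C9=C10) | CC1=CC[C@@H](C(C)=C)C=C1O[Li] | intermediate
3 | (5R,6S)-2,6-dimethyl-5-(prop-1-en-2-yl)cyclohex-2-en-1-one (trans-6-methylcarvone, main epimer) | CC1=CC[C@@H](C(C)=C)[C@H](C)C1=O | intermediate
4 | lithium enolate of 3 | CC1=CC[C@@H](C(C)=C)C(C)=C1O[Li] | intermediate
5 | (5S,6S)-6-(2-chloroethyl)-2,6-dimethyl-5-(prop-1-en-2-yl)cyclohex-2-en-1-one (chloroethyl arm C1–C2 trans to isopropenyl) | CC1=CC[C@@H](C(C)=C)[C@](C)(CCCl)C1=O | intermediate
6 | B-alkyl-9-BBN adduct of 5 (boron on the former =CH2, future C3) | CC1=CC[C@@H](C(C)CB2C3CCCC2CCC3)[C@](C)(CCCl)C1=O | intermediate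
7 | 6-(2-chloroethyl)-5-(1-hydroxypropan-2-yl)-2,6-dimethylcyclohex-2-en-1-one, ring centres as in 5, both epimers at C4 | CC1=CC[C@@H](C(C)CO)[C@](C)(CCCl)C1=O | intermediate
8 | 2-[6-(2-chloroethyl)-4,6-dimethyl-5-oxocyclohex-3-en-1-yl]propanoic acid, ring centres as in 5, both epimers at C4 | CC1=CC[C@@H](C(C)C(=O)O)[C@](C)(CCCl)C1=O | intermediate
9 | dilithium salt of 8: extended dienolate (O–C9=C8, C6=C7) and carboxylate | CC1=C(O[Li])[C@@](C)(CCCl)[C@H](C(C)C(=O)O[Li])C=C1 | intermediate
10 | 2-[6-(2-chloroethyl)-4,6-dimethyl-5-oxocyclohex-2-en-1-yl]propanoic acid (C6=C7 alkene, epimers at C4 and C8) | CC1C=C[C@@H](C(C)C(=O)O)[C@](C)(CCCl)C1=O | intermediate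
11 | iodolactone: cis-fused γ-lactone (C3 carbonyl to 6β-O), 7α-iodide, C9 ketone | CC1[C@H](I)[C@H]2OC(=O)C(C)[C@H]2[C@](C)(CCCl)C1=O | intermediate
12 | enone lactone: cis-fused γ-lactone (C3 to 6β-O), C7=C8–C9=O enone, 10α-(2-chloroethyl), 10β-methyl, epimers at C4 | CC1=C[C@H]2OC(=O)C(C)[C@H]2[C@](C)(CCCl)C1=O | intermediate
13 | lithium enolate (O–C9=C8) from conjugate reduction of 12 | CC1=C(O[Li])[C@@](C)(CCCl)[C@@H]2C(C)C(=O)O[C@@H]2C1 | intermediate
14 | enol triflate lactone: 9-triflyloxy-8(9)-ene, lactone as in 12 | CC1=C(OS(=O)(=O)C(F)(F)F)[C@@](C)(CCCl)[C@@H]2C(C)C(=O)O[C@@H]2C1 | intermediate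
15 | lithium enolate of lactone 14 (C4=C3–OLi) | CC1=C(OS(=O)(=O)C(F)(F)F)[C@@](C)(CCCl)[C@@H]2C(C)=C(O[Li])O[C@@H]2C1 | intermediate
16 | hydroxymethyl lactone: 14 with quaternary C4 bearing CH2OH (C19, face of H5) and CH3 (C18, face of C10) | CC1=C(OS(=O)(=O)C(F)(F)F)[C@@](C)(CCCl)[C@@H]2[C@@](C)(CO)C(=O)O[C@@H]2C1 | intermediate
17 | iodide: 16 with a 2-iodoethyl arm on C10 | CC1=C(OS(=O)(=O)C(F)(F)F)[C@@](C)(CCI)[C@@H]2[C@@](C)(CO)C(=O)O[C@@H]2C1 | intermediate
18 | ring-opened hydroxy amide: C3 as N-methoxy-N-methylamide, free 6β-OH and 19-OH (present as magnesium alkoxides) | CC1=C(OS(=O)(=O)C(F)(F)F)[C@@](C)(CCI)[C@H]([C@@](C)(CO)C(=O)N(C)OC)[C@H](O)C1 | intermediate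
19 | bis(trimethylsilyl) ether of 18 | CC1=C(OS(=O)(=O)C(F)(F)F)[C@@](C)(CCI)[C@H]([C@@](C)(CO[Si](C)(C)C)C(=O)N(C)OC)[C@H](O[Si](C)(C)C)C1 | intermediate
20 | C2 alkyllithium from 19 | CC1=C(OS(=O)(=O)C(F)(F)F)[C@@](C)(CC[Li])[C@H]([C@@](C)(CO[Si](C)(C)C)C(=O)N(C)OC)[C@H](O[Si](C)(C)C)C1 | intermediate
21 | chelated tetrahedral adduct: ring A closed, C3 bearing OLi and N(OMe)Me | CC1=C(OS(=O)(=O)C(F)(F)F)[C@@]2(C)CCC(O[Li])(N(C)OC)[C@](C)(CO[Si](C)(C)C)[C@@H]2[C@H](O[Si](C)(C)C)C1 | intermediate
22 | 6β,19-dihydroxy-3-oxo-11,12,13,14,15,16-hexanorlabd-8-en-9-yl trifluoromethanesulfonate | CC1=C(OS(=O)(=O)C(F)(F)F)[C@@]2(C)CCC(=O)[C@](C)(CO)[C@@H]2[C@H](O)C1 | intermediate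
23 | 3α,6β,19-trihydroxy-11,12,13,14,15,16-hexanorlabd-8-en-9-yl trifluoromethanesulfonate | CC1=C(OS(=O)(=O)C(F)(F)F)[C@@]2(C)CC[C@@H](O)[C@](C)(CO)[C@@H]2[C@H](O)C1 | intermediate
24 | 6β-hydroxy-3α,19-bis(3-methylbutanoyloxy)-11,12,13,14,15,16-hexanorlabd-8-en-9-yl trifluoromethanesulfonate | CC1=C(OS(=O)(=O)C(F)(F)F)[C@@]2(C)CC[C@@H](OC(=O)CC(C)C)[C@](C)(COC(=O)CC(C)C)[C@@H]2[C@H](O)C1 | intermediate
25 | tert-butyl but-2-ynoate | CC#CC(=O)OC(C)(C)C | starting material
26 | alkenylcopper adduct (copper on C2, cis to the vinyl group) | C=C/C(C)=C(\[Cu])C(=O)OC(C)(C)C | intermediate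
27 | tert-butyl (2E)-3-methylpenta-2,4-dienoate | C=C/C(C)=C/C(=O)OC(C)(C)C | intermediate
28 | B-alkyl-9-BBN from 27 (boron on C5 of the dienoate, future C11) | CC(C)(C)OC(=O)/C=C(C)/CCB1C2CCCC1CCC2 | intermediate
29 | tert-butyl 6β-hydroxy-3α,19-bis(3-methylbutanoyloxy)labda-8,13E-dien-15-oate | CC1=C(CC/C(C)=C/C(=O)OC(C)(C)C)[C@@]2(C)CC[C@@H](OC(=O)CC(C)C)[C@](C)(COC(=O)CC(C)C)[C@@H]2[C@H](O)C1 | intermediate
30 | 6β-hydroxy-3α,19-bis(3-methylbutanoyloxy)labda-8,13E-dien-15-oic acid (CNP0333611.1) | CC1=C(CC/C(C)=C/C(=O)O)[C@@]2(C)CC[C@@H](OC(=O)CC(C)C)[C@](C)(COC(=O)CC(C)C)[C@@H]2[C@H](O)C1 | target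

Total step count: 16. Longest linear sequence: 15 steps (steps 1–13, 15 and 16; step 14 makes the side-chain fragment).

Steps most likely to fail

Step 11 (key step). The cyclisation may be undercut by attack of t-BuLi on the triflate sulfur or on the amide before the exchange is complete, or by proton quench of the alkyllithium before it closes the ring. The fallback replaces the organolithium by a stabilised carbanion. It sets out from 19: displacement of iodide with PhSO2Na (DMF, 50 °C) should give the sulfone F1. LiN(i-Pr)2 (2.2 equiv, THF, −78 → 0 °C) then forms the α-sulfonyl carbanion at C2, which acylates on the Weinreb amide (Claisen-type ring closure) to the β-keto sulfone F2. Samarium diiodide (THF/MeOH, −78 °C) removes the sulfonyl group and dilute HCl cleaves the silyl ethers, which comes back to the route at 22.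

Step 15. Transmetalation and reductive elimination at the tetrasubstituted triflate next to quaternary C10 may be slow, so that β-hydride elimination of the alkylpalladium or hydrolysis of the triflate takes over. The fallback forms the hindered C9–C11 bond by a Stille coupling and moves the sp3–sp2 coupling to an unhindered site. It sets out from 24: tributyl(vinyl)stannane, Pd(PPh3)4 and LiCl (dioxane, 90 °C) should give the 9-vinyl diene F3. 9-BBN adds to its terminal CH2 to give the alkylborane F4, which is coupled (Pd(dppf)Cl2, Cs2CO3, DMF/H2O) with tert-butyl (2E)-3-{[(trifluoromethyl)sulfonyl]oxy}but-2-enoate F5, itself made from tert-butyl acetoacetate with Tf2O and aqueous Me4NOH. This forms C12–C13 and comes back to the route at 29.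

Step 5. γ-Deprotonation may be incomplete, protonation may occur at C6 and return the conjugated enone, or the dienolate may be alkylated by the chloroethyl arm. The fallback replaces deconjugation and iodolactonisation by γ-bromination. It sets out from 8: Me3SiOTf/Et3N (CH2Cl2, 0 °C) should give the silyl dienol ether silyl ester F6. N-Bromosuccinimide (THF, −78 °C) brominates C6 anti to the C5 side chain and aqueous work-up gives the γ-bromo enone acid F7. K2CO3 (DMF, rt) then closes the lactone by intramolecular SN2 with inversion at C6, which comes back to the route at 12, so that steps 5 and 6 are both replaced.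

Further compounds

F1 | step 11 | sulfone: 19 with the iodide replaced by phenylsulfonyl at C2 | CC1=C(OS(=O)(=O)C(F)(F)F)[C@@](C)(CCS(=O)(=O)c2ccccc2)[C@H]([C@@](C)(CO[Si](C)(C)C)C(=O)N(C)OC)[C@H](O[Si](C)(C)C)C1
F2 | step 11 | β-keto sulfone: ring A closed, 3-oxo, 2-phenylsulfonyl, 6β- and 19-O-trimethylsilyl | CC1=C(OS(=O)(=O)C(F)(F)F)[C@@]2(C)CC(S(=O)(=O)c3ccccc3)C(=O)[C@](C)(CO[Si](C)(C)C)[C@@H]2[C@H](O[Si](C)(C)C)C1
F3 | step 15 | 9-vinyl diene: 24 with the triflate replaced by vinyl (C11=C12) | CC1=C(C=C)[C@@]2(C)CC[C@@H](OC(=O)CC(C)C)[C@](C)(COC(=O)CC(C)C)[C@@H]2[C@H](O)C1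
F4 | step 15 | B-alkyl-9-BBN from F3 (boron on C12) | CC1=C(CCB3C4CCCC3CCC4)[C@@]2(C)CC[C@@H](OC(=O)CC(C)C)[C@](C)(COC(=O)CC(C)C)[C@@H]2[C@H](O)C1
F5 | step 15 | tert-butyl (2E)-3-{[(trifluoromethyl)sulfonyl]oxy}but-2-enoate | C/C(OS(=O)(=O)C(F)(F)F)=C\C(=O)OC(C)(C)C
F6 | step 5 | trimethylsilyl dienol ether trimethylsilyl ester of 8 | CC1=C(O[Si](C)(C)C)[C@@](C)(CCCl)[C@H](C(C)C(=O)O[Si](C)(C)C)C=C1
F7 | step 5 | γ-bromo enone acid: 8 with 6α-bromide (trans to the C5 side chain) | CC1=C[C@H](Br)[C@@H](C(C)C(=O)O)[C@](C)(CCCl)C1=O
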